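**Retrosynthetic overview**
- The target is unmasked in the last step from its 5,7‑di‑O‑methyl ether; the two methyl ethers are the only protecting groups.
- Key disconnection: the side‑chain bond between the second and third carbon counted from the pyranone. It is made by a visible‑light decarboxylative Giese (1,6‑) addition of the heptadecyl radical, from stearic acid via its N‑acyloxyphthalimide, to a 2‑vinylchromone.
- Enabling feature: the 4‑pyranone ring is a vinylogous ester, O1–C2=C3–C4=O. A vinyl group on C2 extends it to a dienone whose terminal CH2 accepts nucleophilic alkyl radicals. The same vinylogy acidifies the CH2 next to C2, so the vinyl group can be released from a 2‑(dimethylamino)ethyl (Mannich‑type) side chain.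
- Ring order: the benzene ring is bought (phloroacetophenone) and C‑methylated twice. The pyranone is the only ring made (Claisen condensation, then cyclodehydration) and is in place before the key step.

Key step: step 6

Remark on the chemistry: the target has no stereocentre and no stereogenic double bond; it is achiral, so the route needs no stereocontrol.

**Route**

Step 1
Reactants: 1 2,4,6-trihydroxyacetophenone
Product: 2 1-(2,4,6-trihydroxy-3,5-dimethylphenyl)ethan-1-one
Conditions: NaOMe (3 equiv), MeI (2.2 equiv), MeOH, 0 °C to reflux
Reagents that add atoms: iodomethane (CI)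
Why: C‑alkylation of the ambident acylphloroglucinol polyanion in a protic solvent should methylate the two free ring carbons, with the MeI stoichiometry limiting over‑methylation to the dearomatised gem‑dimethyl compound.

Step 2
Reactants: 2 1-(2,4,6-trihydroxy-3,5-dimethylphenyl)ethan-1-one
Product: 3 1-(2-hydroxy-4,6-dimethoxy-3,5-dimethylphenyl)ethan-1-one
Conditions: Me2SO4 (2.1 equiv), K2CO3, acetone, reflux
Reagents that add atoms: dimethyl sulfate (COS(=O)(=O)OC)
Why: Williamson O‑methylation should stop at the diether because the hydroxyl hydrogen‑bonded to the acetyl carbonyl is the least nucleophilic, the two ortho hydroxyls being equivalent until one is capped.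

Step 3
Reactants: 3 1-(2-hydroxy-4,6-dimethoxy-3,5-dimethylphenyl)ethan-1-one; 4 methyl 3-(dimethylamino)propanoate
Product: 6 2-[2-(dimethylamino)ethyl]-5,7-dimethoxy-6,8-dimethyl-4H-chromen-4-one, via amino diketone 5 (not isolated)
Conditions: LiHMDS (3.2 equiv), THF, −78 °C to rt; then HCl, MeOH, 50 °C; aq. NaHCO3 work‑up
Reagents that add atoms: none
Why: Crossed Claisen condensation of the ketone dianion with the ester gives the 1,3‑diketone, which cyclodehydrates under acid (6‑exo‑trig attack of the single free phenol on the distal carbonyl, then loss of water) to the 4‑pyranone, the protonated amine being safe from elimination.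

Step 4
Reactants: 6 2-[2-(dimethylamino)ethyl]-5,7-dimethoxy-6,8-dimethyl-4H-chromen-4-one
Product: 8 2-ethenyl-5,7-dimethoxy-6,8-dimethyl-4H-chromen-4-one, via ammonium iodide 7 (not isolated)
Conditions: MeI (3 equiv), MeCN, rt; evaporate; then K2CO3, MeCN, 40 °C, BHT (trace)
Reagents that add atoms: none
Why: Exhaustive N‑methylation followed by Hofmann‑type E1cB elimination should release the vinyl group, because the CH2 next to C2 is vinylogously alpha to the C4 carbonyl and trimethylamine is a good leaving group.

Step 5
Reactants: 9 octadecanoic acid (stearic acid)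
Product: 10 1,3-dioxoisoindolin-2-yl octadecanoate
Conditions: N‑hydroxyphthalimide (1.1 equiv), DIC (1.1 equiv), DMAP (cat.), CH2Cl2, rt
Reagents that add atoms: N‑hydroxyphthalimide (O=C1c2ccccc2C(=O)N1O)
Why: Steglich‑type carbodiimide esterification converts the fatty acid into its redox‑active N‑acyloxyphthalimide.

Step 6
Reactants: 8 2-ethenyl-5,7-dimethoxy-6,8-dimethyl-4H-chromen-4-one; 10 1,3-dioxoisoindolin-2-yl octadecanoate
Product: 11 5,7-dimethoxy-6,8-dimethyl-2-nonadecyl-4H-chromen-4-one
Conditions: 10 (1.5 equiv), Hantzsch ester (1.5 equiv), Ru(bpy)3(PF6)2 (1 mol%), CH2Cl2 (dilute, degassed), blue LEDs (450 nm), rt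
Reagents that add atoms: none
Why: Reductive quenching of photoexcited Ru(II) by the Hantzsch ester gives Ru(I), which transfers an electron to 10; N–O cleavage and loss of CO2 release the primary heptadecyl radical, which adds to the terminal CH2 of the C2‑vinyl group of 8 (a vinylogous, 1,6‑Giese addition), and the resulting radical, delocalised over the side‑chain carbon next to C2, C3 and the C4 carbonyl oxygen, is quenched by hydrogen‑atom transfer from the Hantzsch ester radical cation (or by reduction and protonation). The closest known reaction type is the visible‑light reductive decarboxylative Giese addition of redox‑active esters to enones, acrylates and vinyl heteroarenes. No ring is closed and no stereocentre is created, the new bond joining two CH2 groups. The step needs site selectivity (vinyl terminus rather than C2 or C3 of the pyranone) and mono‑addition rather than telomerisation: the terminal CH2 is the only unhindered acceptor position and the only one that gives the fully delocalised radical, C2 being fully substituted, and the stabilised, electrophilic adduct radical should be reduced faster than it adds to a second electron‑poor alkene. Hydrogen delivery at the side‑chain carbon or at C3 converges on the same product, because the exocyclic enol‑ether tautomer isomerises to the 4‑pyranone. The methyl ethers keep the arene free of phenolates that would quench the photocatalyst.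

Step 7
Reactants: 11 5,7-dimethoxy-6,8-dimethyl-2-nonadecyl-4H-chromen-4-one
Product: 12 5,7-dihydroxy-6,8-dimethyl-2-nonadecyl-4H-chromen-4-one
Conditions: BBr3 (6 equiv), CH2Cl2, −78 °C to rt; then MeOH, H2O
Reagents that add atoms: none
Why: Lewis‑acid cleavage of both aryl methyl ethers should be easy, the 5‑OMe being assisted by chelation to the C4 carbonyl and the 7‑OMe by its twisted, di‑ortho‑substituted geometry, while the alkyl chain and the pyranone are inert.

**Compound list**
1 | 2,4,6-trihydroxyacetophenone | CC(=O)c1c(O)cc(O)cc1O | starting material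
2 | 1-(2,4,6-trihydroxy-3,5-dimethylphenyl)ethan-1-one | CC(=O)c1c(O)c(C)c(O)c(C)c1O | intermediate
3 | 1-(2-hydroxy-4,6-dimethoxy-3,5-dimethylphenyl)ethan-1-one | CC(=O)c1c(O)c(C)c(OC)c(C)c1OC | intermediate
4 | methyl 3-(dimethylamino)propanoate | COC(=O)CCN(C)C | starting material
5 | 5-(dimethylamino)-1-(2-hydroxy-4,6-dimethoxy-3,5-dimethylphenyl)pentane-1,3-dione | CN(C)CCC(=O)CC(=O)c1c(O)c(C)c(OC)c(C)c1OC | intermediate
6 | 2-[2-(dimethylamino)ethyl]-5,7-dimethoxy-6,8-dimethyl-4H-chromen-4-one | CN(C)CCc1cc(=O)c2c(OC)c(C)c(OC)c(C)c2o1 | intermediate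
7 | 2-(5,7-dimethoxy-6,8-dimethyl-4-oxo-4H-chromen-2-yl)-N,N,N-trimethylethan-1-aminium iodide | C[N+](C)(C)CCc1cc(=O)c2c(OC)c(C)c(OC)c(C)c2o1.[I-] | intermediate
8 | 2-ethenyl-5,7-dimethoxy-6,8-dimethyl-4H-chromen-4-one | C=Cc1cc(=O)c2c(OC)c(C)c(OC)c(C)c2o1 | intermediate
9 | octadecanoic acid (stearic acid) | CCCCCCCCCCCCCCCCCC(=O)O | starting material
10 | 1,3-dioxoisoindolin-2-yl octadecanoate | CCCCCCCCCCCCCCCCCC(=O)ON1C(=O)c2ccccc2C1=O | intermediate
11 | 5,7-dimethoxy-6,8-dimethyl-2-nonadecyl-4H-chromen-4-one | CCCCCCCCCCCCCCCCCCCc1cc(=O)c2c(OC)c(C)c(OC)c(C)c2o1 | intermediate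
12 | 5,7-dihydroxy-6,8-dimethyl-2-nonadecyl-4H-chromen-4-one | CCCCCCCCCCCCCCCCCCCc1cc(=O)c2c(O)c(C)c(O)c(C)c2o1 | target

**Step count**
Total steps: 7. Longest linear sequence: 6 (steps 1, 2, 3, 4, 6, 7); step 5 is a one‑step branch.

**Steps most likely to fail**

Step 6. The adduct radical may add to further vinylchromone (telomerisation), the heptadecyl radical may be reduced before it adds, or a second radical may attack C2 of the product pyranone. The fallback makes the same bond without an alkene, by a nickel‑electrocatalysed doubly decarboxylative C(sp3)–C(sp3) cross‑coupling of two redox‑active esters. It sets out from 3. The dianion of 3 (LiHMDS, THF, −78 °C) is acylated with succinic anhydride to 6-(2-hydroxy-4,6-dimethoxy-3,5-dimethylphenyl)-4,6-dioxohexanoic acid F1. This is cyclodehydrated without isolation (H2SO4 cat., AcOH, 60 °C) to 3-(5,7-dimethoxy-6,8-dimethyl-4-oxo-4H-chromen-2-yl)propanoic acid F2. Esterification with N‑hydroxyphthalimide (DIC, DMAP cat., CH2Cl2) gives 1,3-dioxoisoindolin-2-yl 3-(5,7-dimethoxy-6,8-dimethyl-4-oxo-4H-chromen-2-yl)propanoate F3. F3 and an excess of 10 are then electrolysed (Ni(II)/terpyridine catalyst, sacrificial Zn anode, carbon cathode, DMF, constant current, rt); the excess of the cheaper partner suppresses statistical homocoupling of the chromone fragment. The fallback comes back to the route at 11.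

Step 4. Quaternisation or elimination may stop short, trimethylamine may re‑add to the vinylogous acceptor, and the base may oligomerise the vinylchromone on concentration. The fallback replaces the base‑mediated Hofmann elimination by an oxidative, base‑free Cope syn‑elimination. It sets out from 6. N‑oxidation (mCPBA, 1.0 equiv, CH2Cl2, 0 °C) gives 2-(5,7-dimethoxy-6,8-dimethyl-4-oxo-4H-chromen-2-yl)-N,N-dimethylethan-1-amine N-oxide F4. Gentle warming (THF, 40–60 °C) should eliminate the N‑oxide thermally, the hydroxylamine by‑product being removed by a dilute acid wash. The fallback comes back to the route at 8.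

Step 3. Excess amide base may enolise the amino ester, leading to self‑condensation instead of C‑acylation of the ketone dianion, so that 3 is recovered. The fallback is a Baker–Venkataraman sequence that makes the C–C bond by intramolecular acyl transfer. It sets out from 3. O‑acylation with 3‑(dimethylamino)propanoyl chloride hydrochloride (pyridine, DMAP cat., CH2Cl2) gives 2-acetyl-3,5-dimethoxy-4,6-dimethylphenyl 3-(dimethylamino)propanoate F5. KOt‑Bu in THF (0 °C to rt) then induces enolate O‑to‑C acyl migration. The fallback comes back to the route at 5, which is cyclodehydrated to 6 as in step 3.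

**Further compounds**
F1 | step 6 | 6-(2-hydroxy-4,6-dimethoxy-3,5-dimethylphenyl)-4,6-dioxohexanoic acid | O=C(O)CCC(=O)CC(=O)c1c(O)c(C)c(OC)c(C)c1OC
F2 | step 6 | 3-(5,7-dimethoxy-6,8-dimethyl-4-oxo-4H-chromen-2-yl)propanoic acid | O=C(O)CCc1cc(=O)c2c(OC)c(C)c(OC)c(C)c2o1
F3 | step 6 | 1,3-dioxoisoindolin-2-yl 3-(5,7-dimethoxy-6,8-dimethyl-4-oxo-4H-chromen-2-yl)propanoate | O=C(CCc1cc(=O)c2c(OC)c(C)c(OC)c(C)c2o1)ON1C(=O)c2ccccc2C1=O
F4 | step 4 | 2-(5,7-dimethoxy-6,8-dimethyl-4-oxo-4H-chromen-2-yl)-N,N-dimethylethan-1-amine N-oxide | C[N+](C)([O-])CCc1cc(=O)c2c(OC)c(C)c(OC)c(C)c2o1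
F5 | step 3 | 2-acetyl-3,5-dimethoxy-4,6-dimethylphenyl 3-(dimethylamino)propanoate | CC(=O)c1c(OC(=O)CCN(C)C)c(C)c(OC)c(C)c1OC
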